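**Retrosynthetic overview**
- Structural feature: in the five-membered ring (C1, C2, C3, C3a, C8a), C3a (CH) and C8a (C–Me) lie next to oxygenated C1. They carry the two arms of the seven-membered ring, C4 and C8, trans to each other. This is the footprint of β-vinylation and α-alkylation of 2-methylcyclopent-2-enone, whose ring is kept as the five-membered ring.
- Endgame: the phenol silyl ether, the C1 acetate and the C4 aroyl ester are disconnected first. The C4 α-carbinol and the C5=C6 enone arise together from the α-epoxide of a C4=C5 β,γ-enone by E1cB opening.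
- Seven-membered ring (the only ring built, step 13): ring-closing metathesis at C4=C5 between the C3a vinyl group and an α-methylallyl ketone grown on the C8–C7 arm through a Weinreb amide.
- C1–O α comes from a cis-γ-lactone formed by SN2 attack of the C7 carboxylate on a C1 β-mesylate. The C3 carbinol comes from the C2=C3 enone by isopropyl conjugate addition, reoxidation, α-epoxidation and SmI2.
- Opening move: one-pot union of 1, 2 and 3, forming C3a–C4 and C8a–C8 and setting both ring-fusion stereocentres.

Key step: step 1

Convention: the azulene numbering of the target is used for every intermediate. β is the face of the C8a methyl group and α is the opposite face.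
Assumption: the sense of induction of the ferrocenyl diphosphine with an alkenyl Grignard reagent is taken to follow that of alkyl Grignard reagents; if a pilot run shows the opposite sense, the commercial mirror-image ligand is used.

**Step 1**
Reactants: 1 2-methylcyclopent-2-en-1-one; 2 vinylmagnesium bromide; 3 methyl bromoacetate
Product: 5 methyl 2-[(1S,5S)-1-methyl-2-oxo-5-vinylcyclopentyl]acetate, via bromomagnesium enolate 4 (not isolated)
Conditions: CuBr·SMe2 (5 mol %), (R)-1-[(Sp)-2-(dicyclohexylphosphino)ferrocenyl]ethyldiphenylphosphine (6 mol %), tBuOMe, −78 °C, slow addition of 2 (1.0 M in THF, diluted with tBuOMe, 1.2 equiv); then DMPU, 3 (3 equiv), −78 → 0 °C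
Reagents that add atoms: none
Why: The diphosphine-bound vinylcopper species made from CuBr·SMe2 and 2 binds one π-face of the enone, adds at C3a and reductively eliminates to form C3a–C4, releasing the tetrasubstituted bromomagnesium enolate 4; DMPU then loosens its aggregates so that C8a displaces bromide from 3 in an SN2 step and forms C8a–C8. The closest known reaction type is the copper/ferrocenyl-diphosphine-catalysed asymmetric conjugate addition of Grignard reagents to 2-methylcyclopent-2-enone with sequential enolate alkylation. The step closes no ring, so no mode of closure has to be satisfied. C3a (S) is fixed by the chiral ligand on copper, and C8a (S) by the new C3a vinyl group, which covers the β face of the planar enolate so that 3 enters from the α face and the two arms end up trans. The step needs 1,4- rather than 1,2-addition and alkylation at C8a rather than at C2 or oxygen: the first rests on the soft copper nucleophile and the slow addition of 2 at −78 °C, the second on the substrate itself, because conjugate addition places the enolate double bond only between C1 and C8a and no proton source is present to move it.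

**Step 2**
Reactants: 5 keto ester from step 1
Product: 7 methyl 2-[(1S,5R)-1-methyl-2-oxo-5-vinylcyclopent-3-en-1-yl]acetate, via lithium enolate 6 (not isolated)
Conditions: LiN(iPr)2 (1.05 equiv), THF, −78 °C; then PhS(Cl)=NtBu (1.2 equiv), −78 °C
Reagents that add atoms: none
Why: Mukaiyama dehydrogenation with N-tert-butylbenzenesulfinimidoyl chloride: the ketone can only be deprotonated at C2 because C8a is quaternary and the neopentyl ester CH2 is kinetically slower, the enolate attacks sulfur and the adduct collapses by intramolecular syn elimination at −78 °C, so that the base-sensitive 4-vinylcyclopentenone 7 never meets free base and no stereocentre is touched.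

**Step 3**
Reactants: 7 C2=C3 enone; 8 isopropylmagnesium chloride
Product: 9 methyl 2-[4-isopropyl-1-methyl-2-(trimethylsilyloxy)-5-vinylcyclopent-2-en-1-yl]acetate (C1=C2 silyl enol ether; C3 isopropyl α, C3a vinyl β, C8a methyl β)
Conditions: 8 (1.5 equiv), CuBr·SMe2 (10 mol %), TMSCl (2.5 equiv), DMPU, THF, −78 °C; Et3N, cold aq NaHCO3
Reagents that add atoms: chlorotrimethylsilane, C[Si](C)(C)Cl
Why: Copper-catalysed conjugate addition of a Grignard reagent accelerated by TMSCl should outrun γ-deprotonation at C3a and deliver isopropyl to C3 anti to the C3a vinyl group, the enolate being caught as its silyl enol ether; the new C3 centre is of no consequence because step 4 removes it.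

**Step 4**
Reactants: 9 silyl enol ether
Product: 10 methyl 2-[4-isopropyl-1-methyl-2-oxo-5-vinylcyclopent-3-en-1-yl]acetate (C2=C3 enone with isopropyl on C3; C3a vinyl β, C8a methyl β)
Conditions: Pd(OAc)2 (1.05 equiv), MeCN, rt
Reagents that add atoms: none
Why: Saegusa–Ito oxidation: transmetalation gives a divalent palladium enolate bound at C2 on the β face, anti to isopropyl and syn to the C3 hydrogen, and β-hydride elimination under neutral conditions returns the C2=C3 enone, now with isopropyl on C3, without risk to C3a.

**Step 5**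
Reactants: 10 3-isopropyl enone
Product: 11 2α,3α-epoxide of 10 (oxirane oxygen α on C2 and C3, isopropyl β, C3a vinyl β, C8a methyl β)
Conditions: 30 % aq H2O2 (10 equiv), 1 M aq NaOH (0.3 equiv), MeOH, −10 → 0 °C
Reagents that add atoms: hydrogen peroxide, OO
Why: Weitz–Scheffer epoxidation: hydroperoxide adds to C3 from the α face, anti to the adjacent C3a vinyl group, and the enolate closes the oxirane on that same face, which sets the C3–O bond α (isopropyl β); keeping H2O2 in large excess over NaOH leaves the weakly basic hydroperoxide as the only anion and so holds back γ-deprotonation at C3a, in line with the alkaline epoxidation of 4-alkenylcyclopentenones of the prostaglandin A class.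

**Step 6**
Reactants: 11 epoxy ketone
Product: 12 methyl 2-[4-hydroxy-4-isopropyl-1-methyl-2-oxo-5-vinylcyclopentyl]acetate (C3 OH α, isopropyl β, C3a vinyl β, C8a methyl β)
Conditions: SmI2 (2.5 equiv, 0.1 M in THF), MeOH, THF, −90 °C
Reagents that add atoms: none
Why: Reductive opening of an α,β-epoxy ketone by SmI2: two single-electron transfers break only the C2–O bond next to the carbonyl group and methanol protonates the trivalent samarium enolate, so the C3–O bond keeps its α configuration while ester, vinyl group and, at −90 °C, the ketone are spared.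

**Step 7**
Reactants: 12 β-hydroxy ketone
Product: 13 methyl 2-[2,4-dihydroxy-4-isopropyl-1-methyl-5-vinylcyclopentyl]acetate (C1 OH β, C3 OH α, C3a vinyl β, C8a methyl β)
Conditions: Me4NBH(OAc)3 (5 equiv), MeCN/AcOH 1:1, −30 → −20 °C
Reagents that add atoms: none
Why: Evans–Saksena hydroxyl-directed reduction: the C3 α-hydroxyl replaces an acetate on boron and passes hydride to C1 across the α face, which is also the face free of the β methyl, vinyl and isopropyl groups, so C1–OH should come out β (1,3-anti diol) under mildly acidic conditions that avoid retro-aldol cleavage, and any minor C1 α-epimer would lactonise to 16 and rejoin the route.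

**Step 8**
Reactants: 13 anti diol
Product: 14 C1 β-methanesulfonate of 13 (C3 OH α free)
Conditions: MsCl (1.3 equiv), Et3N (2 equiv), CH2Cl2, −10 °C
Reagents that add atoms: methanesulfonyl chloride, CS(=O)(=O)Cl
Why: Selective sulfonylation: only the secondary C1 hydroxyl reacts because the C3 carbinol is tertiary and flanked by isopropyl and C3a, and the C1–O bond is not broken so C1 stays β.

**Step 9**
Reactants: 14 mesylate
Product: 16 (3aS,4S,5R,6aR)-5-hydroxy-5-isopropyl-3a-methyl-4-vinylhexahydro-2H-cyclopenta[b]furan-2-one, via lithium carboxylate 15 (not isolated)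
Conditions: LiOH·H2O (3 equiv), THF/H2O 3:1, rt → 45 °C; then aq citric acid to pH 4
Reagents that add atoms: lithium hydroxide, [Li+].[OH-]
Why: Saponification followed by intramolecular SN2 lactonisation (5-exo-tet): the carboxylate hangs from the α face of C8a directly behind the β C1–OMs bond, so displacement inverts C1 to the required α C1–O bond, and only this cis-fused γ-lactone is geometrically possible.

**Step 10**
Reactants: 16 cis-γ-lactone
Product: 17 2-[2,4-dihydroxy-4-isopropyl-1-methyl-5-vinylcyclopentyl]-N-methoxy-N-methylacetamide (C1 OH α, C3 OH α, C3a vinyl β, C8a methyl β)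
Conditions: MeNH(OMe)·HCl (4 equiv), iPrMgCl (8, 9 equiv), THF, −20 → 0 °C; sat. aq NH4Cl; used at once
Reagents that add atoms: N,O-dimethylhydroxylamine hydrochloride, CNOC.Cl
Why: Weinreb aminolysis of a lactone: the chloromagnesium amide attacks the C7 carbonyl and cleaves the acyl–oxygen bond, so C1–O keeps its α configuration and C7 becomes an acyl donor that accepts only one carbon nucleophile.

**Step 11**
Reactants: 17 dihydroxy Weinreb amide
Product: 18 C1 α-triethylsilyl ether of 17 (C3 OH α free)
Conditions: TESCl (1.3 equiv), imidazole (3 equiv), DMAP (5 mol %), CH2Cl2, 0 °C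
Reagents that add atoms: chlorotriethylsilane, CC[Si](CC)(CC)Cl
Why: Chemoselective silylation of the secondary C1 alcohol (the crowded tertiary C3 carbinol is inert to TESCl and imidazole) blocks relactonisation and masks C1–OH for the Grignard step, while C3–OH stays free to steer step 14.

**Step 12**
Reactants: 18 silylated Weinreb amide; 19 but-2-enylmagnesium chloride (crotylmagnesium chloride)
Product: 20 1-[4-hydroxy-4-isopropyl-1-methyl-2-(triethylsilyloxy)-5-vinylcyclopentyl]-3-methylpent-4-en-2-one (C1 OTES α, C3 OH α, C3a vinyl β, C8a methyl β; C6 epimer mixture)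
Conditions: 19 (3 equiv, 0.5 M in THF), THF, −78 → −40 °C; cold sat. aq NH4Cl
Reagents that add atoms: none
Why: Weinreb ketone synthesis with an allylic Grignard reagent: 19 reacts through its γ-carbon (SE2' via a six-membered transition state) to form C7–C6 with the branched α-methylallyl connectivity, the magnesium chelate of the tetrahedral adduct prevents a second addition, and a cold buffered quench avoids conjugation; C6 forms as an epimer mixture that step 14 erases.

**Step 13**
Reactants: 20 diene ketone
Product: 21 trans-fused hydroazulenone with C4=C5, C7 ketone, C6 methyl (epimer mixture), C1 OTES α, C3 OH α, isopropyl β, H-3a α, C8a methyl β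
Conditions: second-generation Hoveyda–Grubbs catalyst RuCl2(SIMes)(=CH-C6H4-2-OiPr) (5–10 mol %), 1,4-benzoquinone (20 mol %), CH2Cl2 (2 mM), 40 °C
Reagents that add atoms: none
Why: Ring-closing metathesis (seven-membered ring, C4=C5, necessarily cis): the ruthenium carbene should load at the more accessible α-methylallyl terminus and close onto the C3a vinyl group, the trans arrangement of the two arms on the cyclopentane maps onto an unstrained trans-hydroazulene, high dilution disfavours oligomers and benzoquinone intercepts ruthenium hydrides that would move the β,γ double bond.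

**Step 14**
Reactants: 21 β,γ-unsaturated ketone
Product: 23 (1R,3R,3aR,4R,8aS)-3,4-dihydroxy-3-isopropyl-6,8a-dimethyl-1-(triethylsilyloxy)-2,3,3a,4,8,8a-hexahydroazulen-7(1H)-one, via 4α,5α-epoxy ketone 22 (not isolated)
Conditions: DMDO (1.2 equiv, in acetone), CH2Cl2, −20 °C; evaporate; then DBU (0.5 equiv), CH2Cl2, 0 °C
Reagents that add atoms: dimethyldioxirane, CC1(C)OO1
Why: Epoxidation and E1cB opening of the β,γ-epoxy ketone: DMDO should attack C4=C5 from the convex α face, which carries only H-3a and the hydrogen-bond-donating C3 hydroxyl whereas the β face is covered by C7, C8, the C8a methyl and the C3 isopropyl group, and DBU then removes the C6 hydrogen so that the enolate expels the C5–O bond, leaving C4–OH α and the C5=C6 enone with loss of the C6 stereocentre.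

**Step 15**
Reactants: 24 4-hydroxybenzoic acid
Product: 26 4-(tert-butyldimethylsilyloxy)benzoic acid, via silyl ester 25 (not isolated)
Conditions: TBSCl (2.5 equiv), imidazole (5 equiv), DMF, rt; then AcOH/THF/H2O 3:1:1, rt
Reagents that add atoms: tert-butyldimethylsilyl chloride, CC(C)(C)[Si](C)(C)Cl
Why: Exhaustive silylation followed by selective hydrolysis: the silyl ester is far more labile to aqueous acetic acid than the aryl silyl ether, so only the phenol stays protected.

**Step 16**
Reactants: 23 γ-hydroxy enone; 26 4-(tert-butyldimethylsilyloxy)benzoic acid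
Product: 27 C4 α-[4-(tert-butyldimethylsilyloxy)benzoate] of 23 (C1 OTES α, C3 OH α free)
Conditions: 26 (1.5 equiv), DCC (1.6 equiv), DMAP (0.3 equiv), CH2Cl2, 0 °C → rt
Reagents that add atoms: none
Why: Steglich esterification: the acylpyridinium ion derived from 26 acylates the secondary allylic C4 hydroxyl, the tertiary C3 carbinol being too hindered, and since only the O–H bond reacts C4 keeps its α oxygen.

**Step 17**
Reactants: 27 bis-silyl ester
Product: 28 C1 α-alcohol (27 without the triethylsilyl group; aryl OTBS kept)
Conditions: PPTS (0.2 equiv), MeOH/CH2Cl2 1:1, 0 °C → rt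
Reagents that add atoms: none
Why: Acid-catalysed methanolysis distinguishes the two silyl ethers, since the alkyl TES ether is protonated and cleaved readily whereas the aryl TBS ether, whose oxygen is deactivated by the para ester group, the aroyl ester and the tertiary carbinol tolerate PPTS.

**Step 18**
Reactants: 28 C1 alcohol
Product: 29 C1 α-acetate of 28 (aryl OTBS kept)
Conditions: Ac2O (3 equiv), pyridine (6 equiv), DMAP (0.1 equiv), CH2Cl2, rt
Reagents that add atoms: acetic anhydride, CC(=O)OC(C)=O
Why: DMAP-catalysed acetylation of the only free secondary alcohol, C1–OH, proceeds with retention at C1, and the tertiary C3 carbinol does not react at room temperature.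

**Step 19**
Reactants: 29 silyl-protected target
Product: 30 (1R,3R,3aR,4R,8aS)-1-acetoxy-3-hydroxy-3-isopropyl-6,8a-dimethyl-7-oxo-1,2,3,3a,4,7,8,8a-octahydroazulen-4-yl 4-hydroxybenzoate (target)
Conditions: Bu4NF (1.1 equiv), AcOH (1.2 equiv), THF, 0 °C
Reagents that add atoms: none
Why: Fluoride-induced cleavage of the aryl silyl ether is fast because an acceptor-substituted phenoxide leaves, and the acetic acid buffer keeps acetate, aroyl ester and the γ-acyloxy enone away from base.

**Compound list**
1 | 2-methylcyclopent-2-en-1-one | CC1=CCCC1=O | starting material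
2 | vinylmagnesium bromide | C=C[Mg]Br | starting material
3 | methyl bromoacetate | COC(=O)CBr | starting material
4 | bromomagnesium C1=C8a enolate of (S)-2-methyl-3-vinylcyclopentanone | CC1=C(O[Mg]Br)CC[C@H]1C=C | intermediate
5 | methyl 2-[(1S,5S)-1-methyl-2-oxo-5-vinylcyclopentyl]acetate | O=C1CC[C@@H](C=C)[C@]1(C)CC(=O)OC | intermediate
6 | lithium C1=C2 enolate of 5 | [Li]OC1=CC[C@@H](C=C)[C@]1(C)CC(=O)OC | intermediate
7 | methyl 2-[(1S,5R)-1-methyl-2-oxo-5-vinylcyclopent-3-en-1-yl]acetate | O=C1C=C[C@@H](C=C)[C@]1(C)CC(=O)OC | intermediate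
8 | isopropylmagnesium chloride | CC(C)[Mg]Cl | starting material
9 | C1=C2 trimethylsilyl enol ether, C3 isopropyl α | C[Si](C)(C)OC1=C[C@H](C(C)C)[C@@H](C=C)[C@]1(C)CC(=O)OC | intermediate
10 | methyl 2-[4-isopropyl-1-methyl-2-oxo-5-vinylcyclopent-3-en-1-yl]acetate | O=C1C=C(C(C)C)[C@@H](C=C)[C@]1(C)CC(=O)OC | intermediate
11 | 2α,3α-epoxy ketone | O=C1[C@@H]2O[C@]2(C(C)C)[C@@H](C=C)[C@]1(C)CC(=O)OC | intermediate
12 | β-hydroxy ketone, C3 OH α | O=C1C[C@@](O)(C(C)C)[C@@H](C=C)[C@]1(C)CC(=O)OC | intermediate
13 | 1,3-anti diol, C1 OH β, C3 OH α | O[C@H]1C[C@@](O)(C(C)C)[C@@H](C=C)[C@]1(C)CC(=O)OC | intermediate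
14 | C1 β-mesylate | CS(=O)(=O)O[C@H]1C[C@@](O)(C(C)C)[C@@H](C=C)[C@]1(C)CC(=O)OC | intermediate
15 | lithium carboxylate of 14 | CS(=O)(=O)O[C@H]1C[C@@](O)(C(C)C)[C@@H](C=C)[C@]1(C)CC(=O)[O-].[Li+] | intermediate
16 | (3aS,4S,5R,6aR)-5-hydroxy-5-isopropyl-3a-methyl-4-vinylhexahydro-2H-cyclopenta[b]furan-2-one | O=C1O[C@@H]2C[C@@](O)(C(C)C)[C@@H](C=C)[C@]2(C)C1 | intermediate
17 | dihydroxy Weinreb amide, C1 OH α, C3 OH α | O[C@@H]1C[C@@](O)(C(C)C)[C@@H](C=C)[C@]1(C)CC(=O)N(C)OC | intermediate
18 | C1 α-OTES Weinreb amide | CC[Si](CC)(CC)O[C@@H]1C[C@@](O)(C(C)C)[C@@H](C=C)[C@]1(C)CC(=O)N(C)OC | intermediate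
19 | but-2-enylmagnesium chloride | CC=CC[Mg]Cl | starting material
20 | α-methylallyl ketone (C6 epimers) | CC[Si](CC)(CC)O[C@@H]1C[C@@](O)(C(C)C)[C@@H](C=C)[C@]1(C)CC(=O)C(C)C=C | intermediate
21 | trans-hydroazulene β,γ-enone, C4=C5 (C6 epimers) | CC[Si](CC)(CC)O[C@@H]1C[C@@](O)(C(C)C)[C@H]2C=CC(C)C(=O)C[C@]12C | intermediate
22 | 4α,5α-epoxy ketone (C6 epimers) | CC[Si](CC)(CC)O[C@@H]1C[C@@](O)(C(C)C)[C@H]2[C@@H]3O[C@@H]3C(C)C(=O)C[C@]12C | intermediate
23 | C4 α-hydroxy C5=C6 enone, C1 OTES α | CC[Si](CC)(CC)O[C@@H]1C[C@@](O)(C(C)C)[C@H]2[C@H](O)C=C(C)C(=O)C[C@]12C | intermediate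
24 | 4-hydroxybenzoic acid | OC(=O)c1ccc(O)cc1 | starting material
25 | tert-butyldimethylsilyl 4-(tert-butyldimethylsilyloxy)benzoate | CC(C)(C)[Si](C)(C)OC(=O)c1ccc(O[Si](C)(C)C(C)(C)C)cc1 | intermediate
26 | 4-(tert-butyldimethylsilyloxy)benzoic acid | CC(C)(C)[Si](C)(C)Oc1ccc(cc1)C(=O)O | intermediate
27 | C4 α-aroyl ester, C1 OTES, aryl OTBS | CC[Si](CC)(CC)O[C@@H]1C[C@@](O)(C(C)C)[C@H]2[C@H](OC(=O)c3ccc(O[Si](C)(C)C(C)(C)C)cc3)C=C(C)C(=O)C[C@]12C | intermediate
28 | C1 α-alcohol, aryl OTBS | O[C@@H]1C[C@@](O)(C(C)C)[C@H]2[C@H](OC(=O)c3ccc(O[Si](C)(C)C(C)(C)C)cc3)C=C(C)C(=O)C[C@]12C | intermediate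
29 | C1 α-acetate, aryl OTBS | CC(=O)O[C@@H]1C[C@@](O)(C(C)C)[C@H]2[C@H](OC(=O)c3ccc(O[Si](C)(C)C(C)(C)C)cc3)C=C(C)C(=O)C[C@]12C | intermediate
30 | (1R,3R,3aR,4R,8aS)-1-acetoxy-3-hydroxy-3-isopropyl-6,8a-dimethyl-7-oxo-1,2,3,3a,4,7,8,8a-octahydroazulen-4-yl 4-hydroxybenzoate | CC(=O)O[C@@H]1C[C@@](O)(C(C)C)[C@H]2[C@H](OC(=O)c3ccc(O)cc3)C=C(C)C(=O)C[C@]12C | target

Total step count: 19. Longest linear sequence: 18 (steps 1–14 and 16–19).

**Steps most likely to fail**

**Step 1.**
- What may go wrong: the small sp2 Grignard reagent may be discriminated poorly by the chiral copper complex. The THF it is sold in speeds up ligand-free 1,4- and 1,2-addition. Slow alkylation of the tetrasubstituted magnesium enolate may allow proton transfer and loss of regiocontrol.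
- Fallback: the same two bonds are formed, but the stereochemical information comes from the substrate instead of the catalyst. The fallback sets out from 2 and 3 and comes back to the route at 7, replacing steps 1 and 2. Commercial (S)-4-(tert-butyldimethylsilyloxy)cyclopent-2-en-1-one F1 is iodinated at the α-carbon (I2, pyridine, CH2Cl2) to (S)-4-(tert-butyldimethylsilyloxy)-2-iodocyclopent-2-en-1-one F2. Stille coupling with Me4Sn (PdCl2(PhCN)2, AsPh3, NMP) gives (S)-4-(tert-butyldimethylsilyloxy)-2-methylcyclopent-2-en-1-one F3. The vinylcuprate made from 2 and CuBr·SMe2 adds to C3a anti to the α silyloxy group, and the enolate is alkylated by 3 (DMPU) anti to the new vinyl group, in a prostaglandin-type three-component coupling. This gives methyl 2-[4-(tert-butyldimethylsilyloxy)-1-methyl-2-oxo-5-vinylcyclopentyl]acetate F4. DBU in CH2Cl2 then expels the silanol by E1cB elimination to give 7.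

**Step 5.**
- What may go wrong: addition of hydroperoxide to the crowded C3 may be slower than removal of the doubly allylic C3a hydrogen. That would cause double-bond migration and loss of the C3a configuration. Partial saponification of the ester is a lesser concern.
- Fallback: the oxygen nucleophile is replaced by a boron nucleophile under nearly neutral conditions. The fallback sets out from 10 and comes back at 12, replacing steps 5 and 6. Copper-catalysed conjugate borylation (B2pin2, CuCl, NaOtBu in catalytic amount, DPEphos, MeOH, THF, rt) should place boron on C3 anti to the vinyl group. This gives methyl 2-[4-isopropyl-1-methyl-2-oxo-4-(4,4,5,5-tetramethyl-1,3,2-dioxaborolan-2-yl)-5-vinylcyclopentyl]acetate F5. Oxidation with NaBO3·4H2O in THF/H2O replaces boron by hydroxyl with retention to give 12.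

**Step 13.**
- What may go wrong: ring closure onto the C3a vinyl group, which is flanked by the cis isopropyl and methyl groups, may be slow. This leaves time for hydride-induced migration of either double bond into conjugation with C7 and for oligomerisation.
- Fallback: the ring is closed at the alcohol oxidation level, where C6–H is not acidic and higher temperatures are tolerated. The fallback sets out from 18 and comes back at 21, replacing steps 12 and 13. Reduction of 18 with iBu2AlH (THF, −78 °C) gives 2-[4-hydroxy-4-isopropyl-1-methyl-2-(triethylsilyloxy)-5-vinylcyclopentyl]acetaldehyde F6. Addition of 19 (THF, −78 °C) through its γ-carbon gives the homoallylic alcohol 1-[4-hydroxy-4-isopropyl-1-methyl-2-(triethylsilyloxy)-5-vinylcyclopentyl]-3-methylpent-4-en-2-ol F7 as a mixture at C6 and C7. Ring-closing metathesis (RuCl2(SIMes)(=CH-C6H4-2-OiPr), toluene, 80 °C) gives the C4=C5 cycloheptenol F8. Dess–Martin periodinane with NaHCO3 in CH2Cl2 oxidises only the secondary C7 alcohol to give 21.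

**Further compounds**
F1 | step 1 | (S)-4-(tert-butyldimethylsilyloxy)cyclopent-2-en-1-one | CC(C)(C)[Si](C)(C)O[C@H]1CC(=O)C=C1
F2 | step 1 | (S)-4-(tert-butyldimethylsilyloxy)-2-iodocyclopent-2-en-1-one | CC(C)(C)[Si](C)(C)O[C@H]1CC(=O)C(I)=C1
F3 | step 1 | (S)-4-(tert-butyldimethylsilyloxy)-2-methylcyclopent-2-en-1-one | CC(C)(C)[Si](C)(C)O[C@H]1CC(=O)C(C)=C1
F4 | step 1 | methyl 2-[4-(tert-butyldimethylsilyloxy)-1-methyl-2-oxo-5-vinylcyclopentyl]acetate (C3 OTBS α, C3a vinyl β, C8a methyl β) | O=C1C[C@H](O[Si](C)(C)C(C)(C)C)[C@@H](C=C)[C@]1(C)CC(=O)OC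
F5 | step 5 | methyl 2-[4-isopropyl-1-methyl-2-oxo-4-(4,4,5,5-tetramethyl-1,3,2-dioxaborolan-2-yl)-5-vinylcyclopentyl]acetate (C3 boron α) | O=C1C[C@@](B2OC(C)(C)C(C)(C)O2)(C(C)C)[C@@H](C=C)[C@]1(C)CC(=O)OC
F6 | step 13 | 2-[4-hydroxy-4-isopropyl-1-methyl-2-(triethylsilyloxy)-5-vinylcyclopentyl]acetaldehyde | CC[Si](CC)(CC)O[C@@H]1C[C@@](O)(C(C)C)[C@@H](C=C)[C@]1(C)CC=O
F7 | step 13 | 1-[4-hydroxy-4-isopropyl-1-methyl-2-(triethylsilyloxy)-5-vinylcyclopentyl]-3-methylpent-4-en-2-ol (C6 and C7 mixture) | CC[Si](CC)(CC)O[C@@H]1C[C@@](O)(C(C)C)[C@@H](C=C)[C@]1(C)CC(O)C(C)C=C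
F8 | step 13 | C4=C5 cycloheptenol, 21 with C7–OH in place of the ketone (C6 and C7 mixture) | CC[Si](CC)(CC)O[C@@H]1C[C@@](O)(C(C)C)[C@H]2C=CC(C)C(O)C[C@]12C
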